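**Retrosynthetic overview**

- Feature: the only ring is the cyclohexene C1–C6 (C1 = quaternary carbinol carbon bearing C7H2OBz, C2–OBz, C3=C4, C5–OBz, C6–OH). Its vicinal oxygens on C6 and C5 lie directly beside the carbon-substituted C1, which is the pattern of a 2,3-cis-dihydrodiol of a monosubstituted benzene.
- Disconnections, last to first: C5–OBz (Mitsunobu inversion), O2–Bz and O7–Bz (acylations), C1–O/C2–O (syn-dihydroxylation directed by O6–H), C1–C7 (Stille coupling at the C–Br carbon), C5–O/C6–O (enzymatic cis-dihydroxylation of bromobenzene).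
- Ring order: no ring is closed; the benzene ring of bromobenzene becomes the carbocycle when it is dearomatised in step 1.
- Stereocontrol: C6 and C5 come from the enzyme, C1 and C2 are relayed from O6–H, and C5 is inverted at the end.

Key step: step 1

Assumption and conventions: the ring is numbered C1 (quaternary carbinol carbon, bears C7), C2, C3=C4, C5, C6; β is the ring face of the C6 hydroxyl; TDS = thexyldimethylsilyl = dimethyl(2,3-dimethylbutan-2-yl)silyl; the recombinant strain for step 1 is taken to be at hand, bromobenzene being the commercial starting material.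

**Route**

Step 1
Reactants: 1 bromobenzene
Product: 2 (1S,2S)-3-bromocyclohexa-3,5-diene-1,2-diol (C1 = C–Br; O5–H and O6–H both β)
Conditions: E. coli JM109(pDTG601A) whole cells (toluene dioxygenase), IPTG, glucose feed, air, pH 7, 30–35 °C; EtOAc extraction at pH ≥ 7
Reagents that add atoms: dioxygen, O=O
Why: This is the known arene cis-dihydroxylation of halobenzenes by a Rieske non-haem iron dioxygenase: two electrons from NADH reach the mononuclear iron site through the reductase and ferredoxin components, dioxygen is activated there as an iron-bound (hydro)peroxide, and both of its oxygen atoms are passed to one face of the C5–C6 bond of the bound arene. No ring is closed; the benzene ring is dearomatised to a cyclohexa-3,5-diene and the C5–O and C6–O bonds are the only bonds formed. Both new stereocentres (C5 and C6, each S) are fixed by the active-site pocket, which holds the arene with bromine where the methyl group of toluene sits and exposes a single face of the ortho,meta bond. The step needs ortho,meta regioselectivity (no meta,para or ipso attack) and delivery to one enantiotopic face, and both are characteristic of this enzyme with monosubstituted benzenes whose substituent is larger than fluorine. The diol should accumulate because the host lacks the cis-diol dehydrogenase that would rearomatise it to the catechol, and neutral work-up avoids acid-catalysed dehydration to bromophenol.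

Step 2
Reactants: 2 (1S,2S)-3-bromocyclohexa-3,5-diene-1,2-diol
Product: 3 (1S,6S)-2-bromo-6-(thexyldimethylsilyloxy)cyclohexa-2,4-dien-1-ol (O5–TDS ether; O6–H free)
Conditions: TDSCl (1.05 equiv), imidazole, DMF, −10 °C
Reagents that add atoms: thexyldimethylsilyl chloride, CC(C)C(C)(C)[Si](C)(C)Cl
Why: Regioselective silylation of a diol with a bulky silyl chloride: O6–H is flanked by the C–Br carbon and reacts more slowly, so the TDS group should go onto the distal O5; no stereocentre is formed or touched.

Step 3
Reactants: 3 (1S,6S)-2-bromo-6-(thexyldimethylsilyloxy)cyclohexa-2,4-dien-1-ol; 4 (tributylstannyl)methanol (1.3 equiv)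
Product: 5 (1R,6S)-2-(hydroxymethyl)-6-(thexyldimethylsilyloxy)cyclohexa-2,4-dien-1-ol
Conditions: Pd(PPh3)4 (5 mol%), 1,4-dioxane, degassed, dark, 80 °C
Reagents that add atoms: none
Why: Stille cross-coupling of the alkenyl bromide at C1 with the hydroxymethylstannane, whose α-oxygenated CH2OH group transfers in preference to butyl, forms C1–C7 under neutral conditions that should leave the diene, the free O6–H and the silyl ether intact (the descriptor at C6 changes only because of CIP priorities).

Step 4
Reactants: 5 (1R,6S)-2-(hydroxymethyl)-6-(thexyldimethylsilyloxy)cyclohexa-2,4-dien-1-ol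
Product: 6 [(5S,6R)-6-hydroxy-5-(thexyldimethylsilyloxy)cyclohexa-1,3-dien-1-yl]methyl benzoate
Conditions: BzCl (1.05 equiv), pyridine, CH2Cl2, −40 to −20 °C
Reagents that add atoms: benzoyl chloride, O=C(Cl)c1ccccc1
Why: Chemoselective acylation (benzoylation) of the primary allylic O7–H over the secondary O6–H, which is crowded by the ring and by the cis silyl ether on C5.

Step 5
Reactants: 6 [(5S,6R)-6-hydroxy-5-(thexyldimethylsilyloxy)cyclohexa-1,3-dien-1-yl]methyl benzoate
Product: 8 [(1R,2R,5S,6S)-1,2,6-trihydroxy-5-(thexyldimethylsilyloxy)cyclohex-3-en-1-yl]methyl benzoate, via osmate(VI) ester–TMEDA complex 7 (not isolated)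
Conditions: OsO4 (1.05 equiv), TMEDA (1.1 equiv), CH2Cl2, −78 °C; then ethylenediamine, CH2Cl2, rt
Reagents that add atoms: osmium tetroxide, O=[Os](=O)(=O)=O
Why: Hydrogen-bond-directed syn-dihydroxylation with OsO4·TMEDA: O6–H hydrogen-bonds to an oxo ligand of the reagent and delivers osmium to the allylic C1=C2 bond on the β face, setting C1–O and C2–O cis to O6, while C3=C4 has no allylic hydrogen-bond donor and its β face is screened by the silyl ether; stoichiometric osmium at −78 °C limits over-oxidation, and ethylenediamine should release the diol without harming the benzoate or the silyl ether.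

Step 6
Reactants: 8 [(1R,2R,5S,6S)-1,2,6-trihydroxy-5-(thexyldimethylsilyloxy)cyclohex-3-en-1-yl]methyl benzoate
Product: 9 [(1S,2R,5S,6S)-2-(benzoyloxy)-1,6-dihydroxy-5-(thexyldimethylsilyloxy)cyclohex-3-en-1-yl]methyl benzoate
Conditions: BzCl (1.1 equiv), pyridine, CH2Cl2, −30 to 0 °C
Reagents that add atoms: benzoyl chloride, O=C(Cl)c1ccccc1
Why: Regioselective benzoylation of a triol: the tertiary O1–H is inert under these conditions and O6–H lies between the quaternary C1 and the cis silyl ether on C5, so the allylic secondary O2–H should be acylated first.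

Step 7
Reactants: 9 [(1S,2R,5S,6S)-2-(benzoyloxy)-1,6-dihydroxy-5-(thexyldimethylsilyloxy)cyclohex-3-en-1-yl]methyl benzoate
Product: 10 [(1S,2R,5S,6S)-2-(benzoyloxy)-1,5,6-trihydroxycyclohex-3-en-1-yl]methyl benzoate
Conditions: HF·pyridine, pyridine, THF, 0 °C to rt
Reagents that add atoms: none
Why: Fluoride-mediated desilylation under buffered, weakly acidic conditions, chosen over basic TBAF so that the benzoates should not migrate onto the neighbouring free hydroxyls; no stereocentre is affected.

Step 8
Reactants: 10 [(1S,2R,5S,6S)-2-(benzoyloxy)-1,5,6-trihydroxycyclohex-3-en-1-yl]methyl benzoate; 11 benzoic acid (1.3 equiv)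
Product: 13 [(1S,2R,5R,6S)-2,5-bis(benzoyloxy)-1,6-dihydroxycyclohex-3-en-1-yl]methyl benzoate (CNP0128482.1), via C5 alkoxyphosphonium benzoate 12 (not isolated)
Conditions: PPh3, DIAD (1.3 equiv each), THF, 0 °C to rt
Reagents that add atoms: none
Why: Mitsunobu esterification: only the allylic secondary C5 hydroxyl should be activated and displaced (O1–H is tertiary and C6 is a neopentyl-type centre beside the quaternary C1), and benzoate attacks the C5 alkoxyphosphonium ion from the α face by SN2, inverting C5 from S to R and placing the benzoate trans to O6–H.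

**Compound list**

1 | bromobenzene | Brc1ccccc1 | starting material
2 | (1S,2S)-3-bromocyclohexa-3,5-diene-1,2-diol | BrC1=CC=C[C@H](O)[C@@H]1O | intermediate
3 | (1S,6S)-2-bromo-6-(thexyldimethylsilyloxy)cyclohexa-2,4-dien-1-ol | BrC1=CC=C[C@H](O[Si](C)(C)C(C)(C)C(C)C)[C@@H]1O | intermediate
4 | (tributylstannyl)methanol | CCCC[Sn](CCCC)(CCCC)CO | starting material
5 | (1R,6S)-2-(hydroxymethyl)-6-(thexyldimethylsilyloxy)cyclohexa-2,4-dien-1-ol | OCC1=CC=C[C@H](O[Si](C)(C)C(C)(C)C(C)C)[C@@H]1O | intermediate
6 | [(5S,6R)-6-hydroxy-5-(thexyldimethylsilyloxy)cyclohexa-1,3-dien-1-yl]methyl benzoate | O=C(OCC1=CC=C[C@H](O[Si](C)(C)C(C)(C)C(C)C)[C@@H]1O)c1ccccc1 | intermediate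
7 | cyclic osmate(VI) ester across O1 and O2 (β face) of 8, ligated by TMEDA | O=C(OC[C@]12O[Os](=O)(=O)O[C@@H]2C=C[C@H](O[Si](C)(C)C(C)(C)C(C)C)[C@@H]1O)c1ccccc1.CN(C)CCN(C)C | intermediate (not isolated)
8 | [(1R,2R,5S,6S)-1,2,6-trihydroxy-5-(thexyldimethylsilyloxy)cyclohex-3-en-1-yl]methyl benzoate | O=C(OC[C@@]1(O)[C@H](O)C=C[C@H](O[Si](C)(C)C(C)(C)C(C)C)[C@@H]1O)c1ccccc1 | intermediate
9 | [(1S,2R,5S,6S)-2-(benzoyloxy)-1,6-dihydroxy-5-(thexyldimethylsilyloxy)cyclohex-3-en-1-yl]methyl benzoate | O=C(OC[C@@]1(O)[C@H](OC(=O)c2ccccc2)C=C[C@H](O[Si](C)(C)C(C)(C)C(C)C)[C@@H]1O)c1ccccc1 | intermediate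
10 | [(1S,2R,5S,6S)-2-(benzoyloxy)-1,5,6-trihydroxycyclohex-3-en-1-yl]methyl benzoate | O=C(OC[C@@]1(O)[C@H](OC(=O)c2ccccc2)C=C[C@H](O)[C@@H]1O)c1ccccc1 | intermediate
11 | benzoic acid | OC(=O)c1ccccc1 | starting material
12 | C5 (β) alkoxy(triphenyl)phosphonium benzoate derived from 10 | O=C(OC[C@@]1(O)[C@H](OC(=O)c2ccccc2)C=C[C@H](O[P+](c2ccccc2)(c2ccccc2)c2ccccc2)[C@@H]1O)c1ccccc1.[O-]C(=O)c1ccccc1 | intermediate (not isolated)
13 | [(1S,2R,5R,6S)-2,5-bis(benzoyloxy)-1,6-dihydroxycyclohex-3-en-1-yl]methyl benzoate (CNP0128482.1) | O=C(OC[C@@]1(O)[C@H](OC(=O)c2ccccc2)C=C[C@@H](OC(=O)c2ccccc2)[C@@H]1O)c1ccccc1 | target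

**Summary**

Total step count: 8. Longest linear sequence: 8 steps (1 to 13).

Steps most likely to fail:

1. Step 8 (Mitsunobu inversion at C5). Benzoate may be delivered in SN2′ fashion at C3, or the cis-5,6-diol may tie up the phosphorus reagent as a dioxaphosphorane so that activation at C5 stalls and elimination takes over. The fallback replaces SN2 inversion by oxidation and directed reduction; it sets out from 10 and comes back at 13. The allylic C5 hydroxyl of 10 alone is oxidised with activated MnO2 (CH2Cl2, rt) to the C5 ketone of 10, the enone F1. Reduction with Me4NBH(OAc)3 (MeCN/AcOH, −30 °C; Evans–Saksena reduction) should follow: the β-disposed O1–H (β-hydroxy ketone) and O6–H bind boron and deliver hydride to the β face of C5=O, giving the C5 epimer of 10 with a 5α hydroxyl, F2. Benzoylation of F2 (BzCl 1.0 equiv, 2,4,6-collidine, CH2Cl2, −40 °C) should take the allylic O5–H in preference to the hindered O6–H and give 13.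

2. Step 5 (directed dihydroxylation of the diene). Osmylation may occur at C3=C4 or at both alkenes, the hydrogen bond may fail to control the face, or the benzoate may be lost during osmate cleavage. The fallback is a Woodward–Prévost cis-hydroxylation, which places the two oxygens on the face opposite to the one the electrophile enters; it sets out from 6 and comes back at 9, by-passing 8 and step 6. With I2 and silver benzoate (benzene, rt, dark) the iodonium ion should form on the less hindered α face of C1=C2 and be opened by benzoate at the allylic C2 from the β face, giving the 1α-iodo 2β-benzoate F3. On addition of water and warming with further silver benzoate, the C2 benzoate should displace the tertiary C1 iodide with inversion through neighbouring-group participation, and hydrolysis of the resulting acyloxonium ion should leave the cis (β,β) hydroxy benzoate, expected to carry the ester on the secondary O2, which is 9.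

3. Step 3 (Stille coupling on the labile diene). Transmetallation of the sp3 stannane may be slow, so that thermal aromatisation (loss of silanol or water), Diels–Alder dimerisation of the diene or butyl transfer competes. The fallback is carbonylation then reduction, which needs no transmetallation; it sets out from 3 and comes back at 5. Palladium-catalysed methoxycarbonylation of 3 (Pd(OAc)2, dppp, CO 1 atm, MeOH, Et3N, DMF, 60 °C) should give methyl (5S,6R)-6-hydroxy-5-(thexyldimethylsilyloxy)cyclohexa-1,3-diene-1-carboxylate F4, a dienoate of the same type as the stable cis-dihydrodiols of benzoate esters. Reduction of F4 with DIBAL-H (3 equiv, CH2Cl2, −78 °C) should give 5.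

**Further compounds**

F1 | step 8 | [(1β,6β)-dihydroxy-2β-(benzoyloxy)-5-oxocyclohex-3-en-1-yl]methyl benzoate (C5 ketone of 10) | O=C(OC[C@@]1(O)[C@H](OC(=O)c2ccccc2)C=CC(=O)[C@@H]1O)c1ccccc1
F2 | step 8 | [(1S,2R,5R,6S)-2-(benzoyloxy)-1,5,6-trihydroxycyclohex-3-en-1-yl]methyl benzoate (C5 epimer of 10) | O=C(OC[C@@]1(O)[C@H](OC(=O)c2ccccc2)C=C[C@@H](O)[C@@H]1O)c1ccccc1
F3 | step 5 | [2β-(benzoyloxy)-6β-hydroxy-1α-iodo-5β-(thexyldimethylsilyloxy)cyclohex-3-en-1-yl]methyl benzoate | O=C(OC[C@]1(I)[C@H](OC(=O)c2ccccc2)C=C[C@H](O[Si](C)(C)C(C)(C)C(C)C)[C@@H]1O)c1ccccc1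
F4 | step 3 | methyl (5S,6R)-6-hydroxy-5-(thexyldimethylsilyloxy)cyclohexa-1,3-diene-1-carboxylate | COC(=O)C1=CC=C[C@H](O[Si](C)(C)C(C)(C)C(C)C)[C@@H]1O
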